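All runs are simulated with made-up constants; the scatter is artificial.

Spring carries twice the J of dusk and runs twice as long, but on less E; the hunch sent over was that dusk stays ahead, and a quick number follows from one index.

| setting | grey | violet | red | teal | spring | dusk |
|---|---|---|---|---|---|---|
| J | 0.29 M | 0.46 M | 0.59 M | 0.33 M | 0.60 M | 0.33 M |
| E | 0.495 M | 0.495 M | 0.495 M | 0.40 M | 0.300 M | 0.495 M |
| remark | run made earlier | run made earlier | run made earlier | run made earlier |  |  |
| time |  |  |  |  | 6.0 h | 3.0 h |

- grey (time / min: Q / %, J / %): 8.00: 49.1, 51.8; 25.0: 52.7, 48.4; 40.0: 50.4, 52.4; 60.0: 46.2, 53.8; 90.0: 42.2, 60.5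
- violet (time / min: Q / %, J / %): 8.00: 42.8, 53.1; 25.0: 46.6, 53.0; 40.0: 43.1, 55.8; 60.0: 39.1, 58.1; 90.0: 37.7, 62.8
- red (time / min: Q / %, J / %): 8.00: 40.5, 59.2; 25.0: 40.2, 60.3; 40.0: 39.9, 60.8; 60.0: 38.6, 62.4; 90.0: 35.1, 65.3
- teal (time / min: Q / %, J / %): 8.00: 41.1, 60.1; 25.0: 42.6, 56.8; 40.0: 41.4, 60.3; 60.0: 38.1, 63.5; 90.0: 34.9, 66.9

(readings scatter by 1 percentage point)

- which one finishes higher in amount of Q, in percent of the J charged ("neither" within 2 percentage points) (spring / dusk / neither)
- amount of Q at the end, in percent of the J charged, spring
- amount of Q at the end, in percent of the J charged, dusk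



In the runs Q and J sum to about the J charged, so one number describes a flask at a given moment: the index log10([Q]/[J]), the log-odds of Q against J. Between the second and last readings, grey and teal, the runs nearest dusk in J, lose index at an average of 0.162 h⁻¹, the slope of the index in time, while red, nearest spring in J, reads a smaller 0.0863 h⁻¹. The reckoning offered here also assumes that the index moves one for one with log10[E] charged; grey's last reading, moved so to teal's E, gives Q of 36.0% against 34.9% read, about one scatter away although J differs slightly.

Dusk shares grey's E, so the reckoning here starts it from grey's last reading and carries it on for 1.50 h, to an estimated index of −0.399, or Q near 28.5%. For spring the reckoning here starts from red's last reading, shifted from red's E to spring's, and carries it on for 4.50 h, to an estimated index of −0.876, or Q near 11.8%. The forecast, reading “a fast reversible J + E ⇌ Q, with free E slowly lost to a side path”, names dusk, with 34% (28% to 39%) for dusk and 15% (9% to 20%) for spring; the reckoning here has the same order but lies lower on both.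

The flask ends dusk at 30.2% and spring at 12.5%, so dusk finishes higher by 18 percentage points.

    J + E ⇌ Q (K = 85.0 M⁻¹, k = 0.430 M⁻¹ min⁻¹)
    E → L (k = 0.170 min⁻¹)

A neighbour, the same flask as dusk but charged with 0.20 M of E, takes the same reckoning: grey's last index, shifted to this E and falling at 0.162 h⁻¹ over the same remaining time, reaches −0.793, which reads as Q near 13.9%. The neighbour flask gives 14.9%, with 0.606 equiv of E to J, and ends with 85% of its J unbound and 0.43% of its E unbound.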